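## Retrosynthetic overview

1. Target ⇒ its 5-allyl isomer. The (E)-propenyl group is made last by moving an allyl double bond into conjugation, and no ring or stereocentre is touched.
2. 5-Allyl dihydrobenzofuran ⇒ eugenol + (E)-isoelemicin. This is one oxidative 8–5′/7–O–4′ union, the two-electron counterpart of the neolignan phenol coupling, run on a chiral aryl-λ3-iodane instead of an achiral oxidant.
3. Eugenol is used rather than isoeugenol because its allyl group is not a π-nucleophile. Neither the phenol nor the product then competes with isoelemicin for the oxidised ring.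
4. (E)-Isoelemicin ⇒ 3,4,5-trimethoxybenzaldehyde + EtMgBr, by addition and then E1 dehydration in the same flask.
5. Ring order: both benzene rings are bought and only the dihydrofuran is built. The C8–C5′ bond forms first (sets C3), then O4′ closes on C7 of the quinone-methide-type cation (sets C2, trans).

The sense of induction of the iodoarene toward an external π-nucleophile cannot be predicted with certainty. The handedness of this reagent is chosen so that the (2R,3R) series is formed; both enantiomers of the iodoarene are made in the same way from the respective lactate esters, and the first run shows which is needed.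

## Route

Step 1
Reactants: 1 3,4,5-trimethoxybenzaldehyde
Product: 3 (E)-isoelemicin [1,2,3-trimethoxy-5-((E)-prop-1-enyl)benzene], via benzylic carbinol 2 (not isolated)
Conditions: EtMgBr (1.15 equiv), THF, 0 °C → rt, 1 h; then p-TsOH·H2O (1.3 equiv), toluene, distil off THF, reflux (Dean–Stark), 1 h; Kugelrohr distillation
Reagents that add atoms: ethylmagnesium bromide, CC[Mg]Br
Why: Grignard 1,2-addition gives carbinol 2, whose electron-rich benzylic cation loses a proton (E1 dehydration), and reversible protonation drives the alkene to the thermodynamic E isomer (≥95:5); the racemic carbinol centre is destroyed, so no stereocentre is carried on.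

Step 2
Reactants: 3 (E)-isoelemicin (3 equiv, excess recovered); 4 eugenol (4-allyl-2-methoxyphenol)
Product: 7 (2R,3R)-5-allyl-7-methoxy-3-methyl-2-(3,4,5-trimethoxyphenyl)-2,3-dihydrobenzofuran, via aryloxy-λ3-iodane 5 (not isolated), via O-methyl quinone methide cation 6 (not isolated)
Conditions: C2-symmetric 2-iodo-1,3-bis[1-(mesitylcarbamoyl)ethoxy]benzene (1.2 equiv) of the handedness that delivers (2R,3R)-7, mCPBA (1.05 equiv), AcOH (2.2 equiv), 4 Å MS, CH2Cl2, rt, until peroxide test is negative (iodane drawn as the diacetate); then HFIP (CH2Cl2–HFIP 20:1), 3, −40 °C; 4 (1.0 equiv) added over 2 h; −40 → −20 °C; aq. NaHCO3/Na2S2O3; chromatography (3 and iodoarene recovered)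
Reagents that add atoms: none
Why: Proposed new method: eugenol exchanges onto the C2-symmetric lactamide λ3-iodane to give 5, in which the amide N–H···O hydrogen bonds fold both side arms into a helical pocket that leaves one face of the free ortho carbon open; the β-carbon of 3, the only π-nucleophile present, attacks there in an SN2′ sense as the iodoarene leaves (8–5′ bond), with the trimethoxyphenyl ring stacked endo over the dienone so that ring-face shielding becomes alkene-face selection and sets C3 as R; after tautomerisation the phenol oxygen closes on the O-methylated p-quinone methide 6 anti to the methyl group, setting C2 as R in a reversible closure that favours the trans isomer; the closest known reaction types are the hypervalent-iodine or anodic formal [3+2] cycloaddition of oxidised phenols with (E)-propenylbenzenes (racemic, trans-selective), the enantioselective Kita-type ortho-dearomatisation of phenols with this class of iodoarene, and the Ti–TADDOLate-promoted 2-methoxyquinone/propenylbenzene cycloaddition, where shielding one face of the electrophilic ring is enough to fix the alkene-derived stereocentres of the aromatised dihydrobenzofuran.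

Step 3
Reactants: 7 (2R,3R)-5-allyl-7-methoxy-3-methyl-2-(3,4,5-trimethoxyphenyl)-2,3-dihydrobenzofuran
Product: 8 (2R,3R)-7-methoxy-3-methyl-5-[(E)-prop-1-enyl]-2-(3,4,5-trimethoxyphenyl)-2,3-dihydrobenzofuran (target)
Conditions: [RuClH(CO)(PPh3)3] (2 mol %), toluene, 80 °C, 3 h; AgNO3–silica plug to remove traces of Z isomer
Reagents that add atoms: none
Why: Ru–H insertion/β-hydride elimination (metal-hydride alkene isomerisation) moves the terminal double bond one position into conjugation with the arene, where it stops as the thermodynamic E isomer (≥95:5); the neutral, H2-free conditions leave the benzylic ether and both stereocentres untouched.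

## Compound list

1 | 3,4,5-trimethoxybenzaldehyde | O=Cc1cc(OC)c(OC)c(OC)c1 | starting material
2 | (±)-1-(3,4,5-trimethoxyphenyl)propan-1-ol | CCC(O)c1cc(OC)c(OC)c(OC)c1 | intermediate
3 | (E)-isoelemicin, 1,2,3-trimethoxy-5-[(E)-prop-1-enyl]benzene | C/C=C/c1cc(OC)c(OC)c(OC)c1 | intermediate
4 | eugenol, 4-allyl-2-methoxyphenol | C=CCc1ccc(O)c(OC)c1 | starting material
5 | acetoxy(4-allyl-2-methoxyphenoxy){2,6-bis[1-(mesitylcarbamoyl)ethoxy]phenyl}-λ3-iodane (one enantiomer; the iodoarene unit is drawn without stereodescriptors) | C=CCc1ccc(OI(OC(C)=O)c2c(OC(C)C(=O)Nc3c(C)cc(C)cc3C)cccc2OC(C)C(=O)Nc2c(C)cc(C)cc2C)c(OC)c1 | intermediate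
6 | 2-(5-allyl-2-hydroxy-3-methoxyphenyl)-1-(3,4,5-trimethoxyphenyl)propyl cation (O-methylated p-quinone methide; C8 already fixed, becomes C3 of 7) | C=CCc1cc(OC)c(O)c(c1)[C@@H](C)[CH+]c1cc(OC)c(OC)c(OC)c1 | intermediate
7 | (2R,3R)-5-allyl-7-methoxy-3-methyl-2-(3,4,5-trimethoxyphenyl)-2,3-dihydrobenzofuran (trans) | C=CCc1cc(OC)c2c(c1)[C@@H](C)[C@H](c1cc(OC)c(OC)c(OC)c1)O2 | intermediate
8 | (2R,3R)-7-methoxy-3-methyl-5-[(E)-prop-1-enyl]-2-(3,4,5-trimethoxyphenyl)-2,3-dihydrobenzofuran (trans), CNP0219898.1 | C/C=C/c1cc(OC)c2c(c1)[C@@H](C)[C@H](c1cc(OC)c(OC)c(OC)c1)O2 | target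

## Step count and risks

Total steps: 3. Longest linear sequence: 3 (1 → 3 → 7 → 8).

**Step 2 carries the most risk.**
- The alkene may attack the oxidised eugenol ring at C1 or at the methoxy-bearing carbon instead of the free ortho carbon.
- Acetate may transfer to the ring first and open a racemic free-phenoxenium channel.
- The level and sense of induction with an external carbon nucleophile are untested.
- The fallback gives up reagent control and resolves instead. It sets out from 3 and 4. The same union is run with achiral PhI(OAc)2 in neat HFIP at 0 °C (free phenoxenium ion, established formal [3+2] mode). This gives racemic trans material, that is 7 together with its mirror image (2S,3S)-5-allyl-7-methoxy-3-methyl-2-(3,4,5-trimethoxyphenyl)-2,3-dihydrobenzofuran F1.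
- Preparative SFC on an amylose tris(3,5-dimethylphenylcarbamate) phase separates the two, and the route is rejoined at 7. The same column tops up a merely moderate ee from the main step.

**Step 1 comes next.**
- The acid needed for dehydration can also dimerise the electron-rich styrene to indane-type products.
- The fallback replaces addition/elimination by olefination and geometric equilibration. It sets out from 1. Wittig reaction with ethyltriphenylphosphonium bromide/KOt-Bu in THF gives a Z-rich mixture of 3 and (Z)-isoelemicin F2.
- The mixture is equilibrated without Brønsted acid using PdCl2(MeCN)2 (3 mol %) in CH2Cl2. The route is rejoined at 3.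

**Step 3 is third.**
- Possible problems are incomplete conversion, an E/Z ratio that is hard to upgrade, or a catalyst poisoned by iodine-containing traces from step 2.
- The fallback replaces isomerisation by hydration and elimination. It sets out from 7. Mukaiyama hydration (Co(acac)2, PhSiH3, O2, i-PrOH, then Na2S2O3) gives the Markovnikov alcohol 1-[(2R,3R)-7-methoxy-3-methyl-2-(3,4,5-trimethoxyphenyl)-2,3-dihydrobenzofuran-5-yl]propan-2-ol F3, as a mixture of carbinol epimers.
- MsCl/Et3N converts it into the corresponding methanesulfonate F4. DBU in toluene at 80 °C then removes the more acidic benzylic hydrogen in an anti E2 elimination to give the conjugated E alkene. The route is rejoined at 8.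

## Further compounds

F1 | step 2 | (2S,3S)-5-allyl-7-methoxy-3-methyl-2-(3,4,5-trimethoxyphenyl)-2,3-dihydrobenzofuran | C=CCc1cc(OC)c2c(c1)[C@H](C)[C@@H](c1cc(OC)c(OC)c(OC)c1)O2
F2 | step 1 | (Z)-isoelemicin, 1,2,3-trimethoxy-5-[(Z)-prop-1-enyl]benzene | C/C=C\c1cc(OC)c(OC)c(OC)c1
F3 | step 3 | 1-[(2R,3R)-7-methoxy-3-methyl-2-(3,4,5-trimethoxyphenyl)-2,3-dihydrobenzofuran-5-yl]propan-2-ol (carbinol epimers) | CC(O)Cc1cc(OC)c2c(c1)[C@@H](C)[C@H](c1cc(OC)c(OC)c(OC)c1)O2
F4 | step 3 | 1-[(2R,3R)-7-methoxy-3-methyl-2-(3,4,5-trimethoxyphenyl)-2,3-dihydrobenzofuran-5-yl]propan-2-yl methanesulfonate (epimers) | CC(Cc1cc(OC)c2c(c1)[C@@H](C)[C@H](c1cc(OC)c(OC)c(OC)c1)O2)OS(C)(=O)=O
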